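The route rests on disconnecting the bond between the vinylic CH of the C=C(CH2OH) alkene and the CH2 next to the carbinol carbon. The feature exploited is the (E)-2-ene-1,5-diol array: the vinylic CH lies γ to the primary allylic oxygen, and the CH2 lies β to the secondary carbinol oxygen beside the furanone ring. An α-lithiated 2-(homofarnesyl)allyl imidazolyl sulfide, a masked 3-hydroxypropenyl anion, opens an (S)-3-furyl epoxide at its CH2, joining the C19 and C6 halves and bringing in the stereocentre. A sulfoxide–sulfenate [2,3] shift then moves alkene and oxygen into place, and the furan, a latent furanone, is oxidised last.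

Key step: step 5

Remark: the sulfur-bearing carbon of 11 and 12 and the bridgehead or hemiacetal carbons of 15 and 16 form as epimer mixtures that converge later, so these centres are left undefined in the SMILES.

Step 1
Reactants: 1 (2E,6E)-farnesyl bromide; 2 2-methylprop-2-en-1-ol (methallyl alcohol)
Product: 4 (5E,9E)-6,10,14-trimethyl-2-methylidenepentadeca-5,9,13-trien-1-ol, via dilithiated methallyl alcohol 3 (not isolated)
Conditions: 2 (1.5 equiv), n-BuLi (3.0 equiv), TMEDA, Et2O, 0 °C → rt; then 1, THF, −78 → 0 °C; H2O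
Reagents that add atoms: none
Why: Double deprotonation of methallyl alcohol (O–H, then the allylic CH3) gives a 2-(lithiomethyl)allyl alkoxide whose carbon terminus displaces the primary allylic bromide (allyl-dianion SN2 alkylation); the two carbon termini of this allyl anion are equivalent, so one constitution results and the E-alkenes of the farnesyl unit are not touched.

Step 2
Reactants: 4 (5E,9E)-6,10,14-trimethyl-2-methylidenepentadeca-5,9,13-trien-1-ol
Product: 6 1-methyl-2-{[(5E,9E)-6,10,14-trimethyl-2-methylidenepentadeca-5,9,13-trien-1-yl]sulfanyl}-1H-imidazole, via allylic mesylate 5 (not isolated)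
Conditions: MsCl, Et3N, THF, 0 °C; then 2-mercapto-1-methylimidazole, K2CO3, DMF, rt
Reagents that add atoms: 2-mercapto-1-methylimidazole (methimazole), CN1C=CNC1=S
Why: Sulfonylation of the primary allylic alcohol and S-alkylation of the soft thione sulfur (thiol alkylation) should give the allyl heteroaryl sulfide, and direct and allylic displacement lead to the same product because both CH2 termini of the allyl unit are equivalent.

Step 3
Reactants: 7 furan-3-carbaldehyde
Product: 8 rac-3-(oxiran-2-yl)furan
Conditions: Me3S+ I−, KOH, MeCN (trace H2O), 60 °C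
Reagents that add atoms: trimethylsulfonium iodide, C[S+](C)C.[I-]
Why: Corey–Chaykovsky epoxidation, in which the sulfonium methylide adds to the aldehyde and the betaine closes to the terminal epoxide with loss of dimethyl sulfide.

Step 4
Reactants: 8 rac-3-(oxiran-2-yl)furan
Product: 9 (S)-3-(oxiran-2-yl)furan
Conditions: (S,S)-(salen)Co(III)OAc (0.5–1 mol%), H2O (0.55 equiv), THF, 0 °C → rt; distillation
Reagents that add atoms: none
Why: Jacobsen hydrolytic kinetic resolution, in which the catalyst enantiomer that hydrates the (R)-epoxide leaves the (S)-epoxide, so the only stereocentre of the target is set here under catalyst control.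

Step 5
Reactants: 6 1-methyl-2-{[(5E,9E)-6,10,14-trimethyl-2-methylidenepentadeca-5,9,13-trien-1-yl]sulfanyl}-1H-imidazole; 9 (S)-3-(oxiran-2-yl)furan
Product: 11 (1R,7E,11E)-1-(furan-3-yl)-8,12,16-trimethyl-4-methylidene-3-[(1-methyl-1H-imidazol-2-yl)sulfanyl]heptadeca-7,11,15-trien-1-ol (both C3 epimers), via α-lithio allyl sulfide 10 (not isolated)
Conditions: n-BuLi, THF, −78 °C; then 9, −78 → 0 °C; H2O
Reagents that add atoms: none
Why: n-BuLi removes the proton α to sulfur of 6 to give the 1-thioallyllithium 10, held as an N–Li chelate at the sulfur-bearing carbon, and this carbon attacks the unsubstituted CH2 of epoxide 9 in an SN2 ring opening, which forges the bond between the future vinylic CH and the CH2 next to the carbinol carbon. The closest known reaction type is the α-alkylation of metalated allyl heteroaryl sulfides used as masked 3-hydroxypropenyl anions (Biellmann-type coupling), combined with epoxide opening by sulfur-stabilised carbanions. No ring is closed. The carbinol stereocentre is not created here but carried over from 9 with no bond to it broken, so (S)-9 gives the (1R) alcohol (the descriptor changes only through CIP priorities), while the new C–S centre forms as an epimer mixture that step 6 erases. The step needs α- rather than γ-attack of the allyl anion, which the imidazole chelate should secure, and attack at the terminal rather than the furyl-bearing epoxide carbon, which the SN2 character in the absence of a Lewis acid should secure.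

Step 6
Reactants: 11 (1R,7E,11E)-1-(furan-3-yl)-8,12,16-trimethyl-4-methylidene-3-[(1-methyl-1H-imidazol-2-yl)sulfanyl]heptadeca-7,11,15-trien-1-ol
Product: 14 (1R,3E,7E,11E)-1-(furan-3-yl)-4-(hydroxymethyl)-8,12,16-trimethylheptadeca-3,7,11,15-tetraen-1-ol, via allyl sulfoxide 12 (not isolated), via allyl sulfenate 13 (not isolated)
Conditions: mCPBA (1.0 equiv), CH2Cl2, −78 °C; then Et2NH, MeOH, rt
Reagents that add atoms: mCPBA (3-chloroperoxybenzoic acid), OOC(=O)c1cccc(Cl)c1
Why: The peracid should oxidise sulfur much faster than the alkenes or the furan at −78 °C, and sulfoxide 12 equilibrates by Mislow–Evans [2,3]-sigmatropic shift with sulfenate 13, which the amine cleaves at S–O; the envelope transition state with the CH2CH(OH)-furyl substituent pseudo-equatorial places it trans to the CH2O carbon (the preference that also makes SeO2 allylic oxidations E-selective), so the (3E) alkene and the primary allylic alcohol should result with C1 untouched.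

Step 7
Reactants: 14 (1R,3E,7E,11E)-1-(furan-3-yl)-4-(hydroxymethyl)-8,12,16-trimethylheptadeca-3,7,11,15-tetraen-1-ol
Product: 17 Hippolide C [4-((1R,3E,7E,11E)-1-hydroxy-4-(hydroxymethyl)-8,12,16-trimethylheptadeca-3,7,11,15-tetraen-1-yl)furan-2(5H)-one], via furan endoperoxide 15 (not isolated), via 5-hydroxybutenolide 16 (not isolated)
Conditions: O2, hν (visible), Rose Bengal (cat.), i-Pr2NEt, CH2Cl2, −78 °C; then EtOH, NaBH4, 0 °C; 1 M HCl
Reagents that add atoms: oxygen, O=O
Why: Singlet oxygen should add [4+2] to the furan faster than it undergoes ene reactions with the trisubstituted alkenes at −78 °C, the hindered amine removes the endoperoxide bridgehead proton remote from the substituent (Kornblum–DeLaMare fragmentation) to give the 4-substituted 5-hydroxybutenolide 16, and borohydride reduction of its ring-opened aldehyde form followed by acid lactonisation should give the 4-substituted furan-2(5H)-one without touching the carbinol stereocentre.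

Compound list
1 | (2E,6E)-farnesyl bromide [(2E,6E)-1-bromo-3,7,11-trimethyldodeca-2,6,10-triene] | CC(C)=CCC/C(C)=C/CC/C(C)=C/CBr | starting material
2 | 2-methylprop-2-en-1-ol (methallyl alcohol) | CC(=C)CO | starting material
3 | dilithiated methallyl alcohol [lithium 2-(lithiomethyl)prop-2-en-1-olate] | [Li]CC(=C)CO[Li] | intermediate
4 | (5E,9E)-6,10,14-trimethyl-2-methylidenepentadeca-5,9,13-trien-1-ol | CC(C)=CCC/C(C)=C/CC/C(C)=C/CCC(=C)CO | intermediate
5 | (5E,9E)-6,10,14-trimethyl-2-methylidenepentadeca-5,9,13-trien-1-yl methanesulfonate | CC(C)=CCC/C(C)=C/CC/C(C)=C/CCC(=C)COS(C)(=O)=O | intermediate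
6 | 1-methyl-2-{[(5E,9E)-6,10,14-trimethyl-2-methylidenepentadeca-5,9,13-trien-1-yl]sulfanyl}-1H-imidazole | CC(C)=CCC/C(C)=C/CC/C(C)=C/CCC(=C)CSc1nccn1C | intermediate
7 | furan-3-carbaldehyde | O=Cc1ccoc1 | starting material
8 | rac-3-(oxiran-2-yl)furan | C1OC1c1ccoc1 | intermediate
9 | (S)-3-(oxiran-2-yl)furan | C1[C@@H](O1)c2ccoc2 | intermediate
10 | α-lithio derivative of 6 (lithium at the sulfur-bearing carbon) | CC(C)=CCC/C(C)=C/CC/C(C)=C/CCC(=C)C([Li])Sc1nccn1C | intermediate
11 | (1R,7E,11E)-1-(furan-3-yl)-8,12,16-trimethyl-4-methylidene-3-[(1-methyl-1H-imidazol-2-yl)sulfanyl]heptadeca-7,11,15-trien-1-ol (C3 epimers) | CC(C)=CCC/C(C)=C/CC/C(C)=C/CCC(=C)C(C[C@@H](O)c1ccoc1)Sc1nccn1C | intermediate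
12 | S-oxide (sulfoxide) of 11 | CC(C)=CCC/C(C)=C/CC/C(C)=C/CCC(=C)C(C[C@@H](O)c1ccoc1)S(=O)c1nccn1C | intermediate
13 | (2E)-allyl sulfenate ester, O–S(1-methylimidazol-2-yl) derivative of 14 at the primary oxygen | CC(C)=CCC/C(C)=C/CC/C(C)=C/CC/C(=C\C[C@@H](O)c1ccoc1)COSc1nccn1C | intermediate
14 | (1R,3E,7E,11E)-1-(furan-3-yl)-4-(hydroxymethyl)-8,12,16-trimethylheptadeca-3,7,11,15-tetraen-1-ol | CC(C)=CCC/C(C)=C/CC/C(C)=C/CC/C(=C\C[C@@H](O)c1ccoc1)CO | intermediate
15 | furan endoperoxide of 14 (5-substituted 2,3,7-trioxabicyclo[2.2.1]hept-5-ene) | CC(C)=CCC/C(C)=C/CC/C(C)=C/CC/C(=C\C[C@@H](O)C1=CC2OOC1O2)CO | intermediate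
16 | 5-hydroxy-4-[(1R,3E,7E,11E)-1-hydroxy-4-(hydroxymethyl)-8,12,16-trimethylheptadeca-3,7,11,15-tetraen-1-yl]furan-2(5H)-one (C5 epimers) | CC(C)=CCC/C(C)=C/CC/C(C)=C/CC/C(=C\C[C@@H](O)C1=CC(=O)OC1O)CO | intermediate
17 | Hippolide C, 4-[(1R,3E,7E,11E)-1-hydroxy-4-(hydroxymethyl)-8,12,16-trimethylheptadeca-3,7,11,15-tetraen-1-yl]furan-2(5H)-one | CC(C)=CCC/C(C)=C/CC/C(C)=C/CC/C(=C\C[C@@H](O)C1=CC(=O)OC1)CO | target

Total step count: 7. Longest linear sequence: 5 steps (steps 1, 2, 5, 6, 7).

Steps most likely to fail

Step 5 (key step). The thioallyl anion may react through its γ (CH2=) terminus, the epoxide may open at the furyl-bearing carbon, or ring opening may be too slow for the anion to survive. The fallback replaces the epoxide by a primary iodide that has a single electrophilic carbon. It sets out from racemic epoxide 8: hydrolytic kinetic resolution with the enantiomeric (R,R)-catalyst and 0.45 equiv of water, this time collecting the diol, gives (S)-1-(furan-3-yl)ethane-1,2-diol F1. Selective primary sulfonylation (TsCl, cat. Bu2SnO, Et3N) gives (S)-2-(furan-3-yl)-2-hydroxyethyl 4-methylbenzenesulfonate F2. Silylation (TBSOTf, 2,6-lutidine) gives (S)-2-[(tert-butyldimethylsilyl)oxy]-2-(furan-3-yl)ethyl 4-methylbenzenesulfonate F3, and NaI in acetone gives tert-butyl{[(1S)-1-(furan-3-yl)-2-iodoethyl]oxy}dimethylsilane F4. Alkylation of 10 (from 6 and n-BuLi) with F4 in THF/HMPA at −78 °C should give the tert-butyldimethylsilyl ether of 11 F5, and TBAF returns to the route at 11.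

Step 6. Part of the material may pass through the [2,3] transition state with the side chain pseudo-axial, which erodes the E geometry of the new trisubstituted alkene. The fallback replaces kinetic control by thermodynamic control through a 2-alkyl enal. It sets out from 11: TESCl and imidazole give the triethylsilyl ether of 11 F6. Oxidation and rearrangement as in step 6 pass through the silylated sulfoxide F7 and the silylated sulfenate F8 to the silylated allylic alcohol F9 as an E/Z mixture. MnO2 gives the enal, which catalytic DABCO should equilibrate to the silylated (E)-enal F10 (formyl group trans to the β-substituent, as in tiglic versus angelic aldehyde). NaBH4/CeCl3 returns the pure (E)-alcohol F9, and TBAF returns to the route at 14.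

Step 1. Halogen–metal exchange with Wurtz-type homocoupling, attack at the tertiary allylic terminus of the bromide, or incomplete second deprotonation may consume the dianion or the bromide. The fallback builds the 2-substituted allyl alcohol by α-methylenation of an aldehyde instead. It sets out from 1: coupling with the Grignard reagent of 2-(2-bromoethyl)-1,3-dioxolane (cat. Li2CuCl4, THF, 0 °C) gives 2-[(4E,8E)-5,9,13-trimethyltetradeca-4,8,12-trien-1-yl]-1,3-dioxolane F11. Mild acetal hydrolysis (PPTS, wet acetone) gives (5E,9E)-6,10,14-trimethylpentadeca-5,9,13-trienal F12. Organocatalytic α-methylenation (aq. CH2O, cat. pyrrolidine and propionic acid) gives (5E,9E)-6,10,14-trimethyl-2-methylidenepentadeca-5,9,13-trienal F13, and NaBH4/CeCl3 returns to the route at 4.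

Further compounds
F1 | step 5 | (S)-1-(furan-3-yl)ethane-1,2-diol | OC[C@@H](O)c1ccoc1
F2 | step 5 | (S)-2-(furan-3-yl)-2-hydroxyethyl 4-methylbenzenesulfonate | Cc1ccc(cc1)S(=O)(=O)OC[C@@H](O)c1ccoc1
F3 | step 5 | (S)-2-[(tert-butyldimethylsilyl)oxy]-2-(furan-3-yl)ethyl 4-methylbenzenesulfonate | Cc1ccc(cc1)S(=O)(=O)OC[C@@H](O[Si](C)(C)C(C)(C)C)c1ccoc1
F4 | step 5 | tert-butyl{[(1S)-1-(furan-3-yl)-2-iodoethyl]oxy}dimethylsilane | IC[C@@H](O[Si](C)(C)C(C)(C)C)c1ccoc1
F5 | step 5 | tert-butyldimethylsilyl ether of 11 | CC(C)=CCC/C(C)=C/CC/C(C)=C/CCC(=C)C(C[C@@H](O[Si](C)(C)C(C)(C)C)c1ccoc1)Sc1nccn1C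
F6 | step 6 | triethylsilyl ether of 11 | CC(C)=CCC/C(C)=C/CC/C(C)=C/CCC(=C)C(C[C@@H](O[Si](CC)(CC)CC)c1ccoc1)Sc1nccn1C
F7 | step 6 | S-oxide of F6 | CC(C)=CCC/C(C)=C/CC/C(C)=C/CCC(=C)C(C[C@@H](O[Si](CC)(CC)CC)c1ccoc1)S(=O)c1nccn1C
F8 | step 6 | allyl sulfenate ester from F7 | CC(C)=CCC/C(C)=C/CC/C(C)=C/CC/C(=C\C[C@@H](O[Si](CC)(CC)CC)c1ccoc1)COSc1nccn1C
F9 | step 6 | triethylsilyl ether (secondary oxygen) of 14, (E)-isomer | CC(C)=CCC/C(C)=C/CC/C(C)=C/CC/C(=C\C[C@@H](O[Si](CC)(CC)CC)c1ccoc1)CO
F10 | step 6 | (E)-enal from F9 | CC(C)=CCC/C(C)=C/CC/C(C)=C/CC/C(=C\C[C@@H](O[Si](CC)(CC)CC)c1ccoc1)C=O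
F11 | step 1 | 2-[(4E,8E)-5,9,13-trimethyltetradeca-4,8,12-trien-1-yl]-1,3-dioxolane | CC(C)=CCC/C(C)=C/CC/C(C)=C/CCCC1OCCO1
F12 | step 1 | (5E,9E)-6,10,14-trimethylpentadeca-5,9,13-trienal | CC(C)=CCC/C(C)=C/CC/C(C)=C/CCCC=O
F13 | step 1 | (5E,9E)-6,10,14-trimethyl-2-methylidenepentadeca-5,9,13-trienal | CC(C)=CCC/C(C)=C/CC/C(C)=C/CCC(=C)C=O
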